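The route makes all three aryl C–O bonds of the benzo ring last. In the chromone, O1 (on C8a) and the hydroxyl oxygens on C5 and C7 all sit ortho or para to C4a. C4a carries the C4 carbonyl, so these are exactly the positions a ketone activates for fluoride displacement. One pot therefore turns an open-chain 1-(2,4,6-trifluorophenyl)-1,3-diketone bearing the C27 chain into the protected chromone. The enolate oxygen closes the pyranone ring (C8a–O1), then benzyl alcohol replaces the fluorides at C7 and C5. The precursor comes in two steps from octacosanoic acid and 2′,4′,6′-trifluoroacetophenone, and one hydrogenolysis finishes the synthesis.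

Key step: step 3

Remark on the chemistry: the target (C36H60O4, unbranched C27 chain on C2) has no stereocentre and no stereogenic double bond, so it is achiral and no enantiomer has to be chosen.

Step 1
Reactants: 1 octacosanoic acid
Product: 2 octacosanoyl chloride
Conditions: SOCl2 (2 equiv), DMF (cat.), toluene, 70 °C; evaporation, toluene chase; used crude
Reagents that add atoms: thionyl chloride, O=S(Cl)Cl
Why: Acyl chloride formation (nucleophilic acyl substitution, DMF-catalysed through the Vilsmeier-type chloroiminium salt) is reliable for saturated fatty acids, warm toluene keeps the wax acid dissolved, and the by-products leave as gases.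

Step 2
Reactants: 2 octacosanoyl chloride; 3 2′,4′,6′-trifluoroacetophenone (1.2 equiv)
Product: 4 1-(2,4,6-trifluorophenyl)triacontane-1,3-dione (expected mainly as the chelated enol)
Conditions: MgBr2·OEt2 (2.5 equiv), CH2Cl2, then i-Pr2NEt (3 equiv) dropwise, 25 → 35 °C; 1 M HCl work-up
Reagents that add atoms: none
Why: In this soft-enolisation, Claisen-type C-acylation, Mg(II) coordination acidifies the methyl ketone enough for an amine base and the product is held as its magnesium chelate (no second acylation), while no hard nucleophile is present to touch the C–F bonds and no cryogenic temperature makes the wax chloride precipitate.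

Step 3
Reactants: 4 1-(2,4,6-trifluorophenyl)triacontane-1,3-dione; 5 benzyl alcohol
Product: 8 5,7-bis(benzyloxy)-2-heptacosyl-4H-chromen-4-one, via 5,7-difluoro-2-heptacosyl-4H-chromen-4-one 6 (not isolated), via 7-(benzyloxy)-5-fluoro-2-heptacosyl-4H-chromen-4-one 7 (not isolated)
Conditions: Cs2CO3 (5 equiv), powdered 4 Å MS, NMP–toluene 4:1 (0.05 M), Ar, 80 °C until 4 is consumed; then BnOH (6 equiv), same flask, 120 °C
Reagents that add atoms: benzyl alcohol (5, two equivalents incorporated), OCc1ccccc1
Why: Cs2CO3 turns 4 into its enolate, whose oxygen on chain C3 (the future O1 on C2) adds to one ortho C–F carbon (the future C8a) to give a Meisenheimer adduct with the charge on C4a and the C4 carbonyl oxygen, and loss of fluoride gives 6; once the alcohol is added, carbonate-generated benzyloxide replaces the para fluoride at C7 (7) and then the ortho fluoride at C5 (8) by the same addition–elimination, and the opposite order would converge on the same 8. The closest known reaction types are the carbonate-mediated closure of 1-(2-fluoroaryl)-1,3-diketones to chromones and the iterative displacement of fluoride by oxygen nucleophiles on polyfluorinated aryl ketones and polyfluorochromones, here simply run one after the other in one flask. The pyranone ring closes by a six-membered intramolecular SNAr, formally a 6-endo-trig addition to the C8a=C4a–C4=O unit followed by elimination, whereas C-arylation through chain C2 would need a four-membered ring, so only O-arylation can occur. No stereocentre is formed. Regiochemistry needs no control, because the two ortho fluorides of 4 are equivalent by symmetry and closure leaves exactly one ortho (C5) and one para (C7) fluoride, and since all three oxygens are mutually meta, each new alkoxy group donates into C4a, C6 and C8 but not into the remaining C–F carbon, so the deactivation is only indirect. Chemoselectivity is secured by adding the alcohol only after 4 is consumed (no retro-Claisen cleavage of the electron-poor aroyl diketone), by the weak base (low standing alkoxide concentration, so attack at C2 stays reversible and C1′ is hardly deprotonated), by the sieves (no hydroxide) and by argon (no benzaldehyde to condense at C1′).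

Step 4
Reactants: 8 5,7-bis(benzyloxy)-2-heptacosyl-4H-chromen-4-one
Product: 9 5,7-dihydroxy-2-heptacosyl-4H-chromen-4-one (target)
Conditions: H2 (1 atm), 10% Pd/C, THF, 40 °C; stopped after uptake of 2 equiv H2; hot filtration
Reagents that add atoms: none
Why: Heterogeneous catalytic hydrogenolysis of aryl benzyl ethers is much faster than saturation of the trisubstituted, oxygen-substituted C2–C3 double bond of a chromone, and warm THF keeps both 8 and 9 in solution.

Compound list
1 | octacosanoic acid | CCCCCCCCCCCCCCCCCCCCCCCCCCCC(=O)O | starting material
2 | octacosanoyl chloride | CCCCCCCCCCCCCCCCCCCCCCCCCCCC(=O)Cl | intermediate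
3 | 2′,4′,6′-trifluoroacetophenone | CC(=O)c1c(F)cc(F)cc1F | starting material
4 | 1-(2,4,6-trifluorophenyl)triacontane-1,3-dione | CCCCCCCCCCCCCCCCCCCCCCCCCCCC(=O)CC(=O)c1c(F)cc(F)cc1F | intermediate
5 | benzyl alcohol | OCc1ccccc1 | starting material
6 | 5,7-difluoro-2-heptacosyl-4H-chromen-4-one (formed and consumed in step 3) | CCCCCCCCCCCCCCCCCCCCCCCCCCCc1cc(=O)c2c(F)cc(F)cc2o1 | intermediate
7 | 7-(benzyloxy)-5-fluoro-2-heptacosyl-4H-chromen-4-one (formed and consumed in step 3) | CCCCCCCCCCCCCCCCCCCCCCCCCCCc1cc(=O)c2c(F)cc(OCc3ccccc3)cc2o1 | intermediate
8 | 5,7-bis(benzyloxy)-2-heptacosyl-4H-chromen-4-one | CCCCCCCCCCCCCCCCCCCCCCCCCCCc1cc(=O)c2c(OCc3ccccc3)cc(OCc3ccccc3)cc2o1 | intermediate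
9 | 5,7-dihydroxy-2-heptacosyl-4H-chromen-4-one (achiral) | CCCCCCCCCCCCCCCCCCCCCCCCCCCc1cc(=O)c2c(O)cc(O)cc2o1 | target

Total step count: 4. Longest linear sequence: 4 steps (1 → 2 → 4 → 8 → 9).

Steps most likely to fail

Step 3.
- **What may go wrong:** The sequence may stall before the last fluoride is replaced, because the first alkoxy group weakens the activation by C4. Hydroxide from traces of water may compete and give a phenoxide that shuts the ring down. A benzyl group may be lost by attack of benzyloxide or fluoride on the benzylic carbon before the last displacement. Benzyloxide may also open the pyranone ring at C2.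
- **Fallback:** The oxygens are placed first and the ring is closed by condensation. This route sets out from 2 and comes back at 8.
- **How it runs:** 2 O-acylates commercial 1-[2,4-bis(benzyloxy)-6-hydroxyphenyl]ethan-1-one (pyridine, DMAP, CH2Cl2, 35 °C) to give 2-acetyl-3,5-bis(benzyloxy)phenyl octacosanoate F1. t-BuOK in THF then moves the acyl group from oxygen to the acetyl carbon (Baker–Venkataraman rearrangement) to give 1-[2,4-bis(benzyloxy)-6-hydroxyphenyl]triacontane-1,3-dione F2. Catalytic p-TsOH in toluene at 80 °C cyclodehydrates this diketone to 8.

Step 2.
- **What may go wrong:** The amine may convert 2 into its ketene. O-acylation or double acylation may occur. Conversion may be slow because the wax chloride is poorly soluble.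
- **Fallback:** The other C–C bond of the diketone is made (chain C1–C2 instead of C2–C3). This route sets out from 2 and comes back at 4.
- **How it runs:** 2 acylates Meldrum's acid (pyridine, CH2Cl2, 0 °C → rt) to give 5-(1-hydroxyoctacosylidene)-2,2-dimethyl-1,3-dioxane-4,6-dione F3. Heating with t-BuOH in toluene gives tert-butyl 3-oxotriacontanoate F4. MgCl2/Et3N-mediated C-acylation with commercial 2,4,6-trifluorobenzoyl chloride in CH2Cl2 gives tert-butyl 3-oxo-2-(2,4,6-trifluorobenzoyl)triacontanoate F5. TFA in CH2Cl2 removes the tert-butyl group, and the resulting β-keto acid decarboxylates to 4.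

Step 4.
- **What may go wrong:** The C2–C3 double bond may be over-reduced. The reaction may also stall if the sparingly soluble phenol deposits on the catalyst.
- **Fallback:** A non-reductive Lewis-acid ether cleavage is used. It sets out from 8 and comes back at 9.
- **How it runs:** BCl3 with pentamethylbenzene as benzyl-cation scavenger in CH2Cl2 at −20 → 0 °C should cleave both aryl benzyl ethers, the C5 ether first through chelation to the C4 carbonyl. Aqueous work-up releases 9. No hydrogen source is present, so the double bond cannot be reduced. The fallback makes no compound outside the list (entry F0).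

Further compounds
F1 | step 3 | 2-acetyl-3,5-bis(benzyloxy)phenyl octacosanoate | CCCCCCCCCCCCCCCCCCCCCCCCCCCC(=O)Oc1cc(OCc2ccccc2)cc(OCc2ccccc2)c1C(C)=O
F2 | step 3 | 1-[2,4-bis(benzyloxy)-6-hydroxyphenyl]triacontane-1,3-dione | CCCCCCCCCCCCCCCCCCCCCCCCCCCC(=O)CC(=O)c1c(O)cc(OCc2ccccc2)cc1OCc1ccccc1
F3 | step 2 | 5-(1-hydroxyoctacosylidene)-2,2-dimethyl-1,3-dioxane-4,6-dione | CCCCCCCCCCCCCCCCCCCCCCCCCCCC(O)=C1C(=O)OC(C)(C)OC1=O
F4 | step 2 | tert-butyl 3-oxotriacontanoate | CCCCCCCCCCCCCCCCCCCCCCCCCCCC(=O)CC(=O)OC(C)(C)C
F5 | step 2 | tert-butyl 3-oxo-2-(2,4,6-trifluorobenzoyl)triacontanoate (C2 configurationally labile, enolisable, not defined) | CCCCCCCCCCCCCCCCCCCCCCCCCCCC(=O)C(C(=O)OC(C)(C)C)C(=O)c1c(F)cc(F)cc1F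
F0 | step 4 | none | none
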